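**Plan**
Locants: ring A is the acylated resorcinol ring (C1'–C6'), ring B is the 4-hydroxyphenyl ring, and the side chain is C1''–C8''. The retrosynthesis cuts (a) the enone Cα=Cβ bond, (b) C2''–OH back to C2''–B, and (c) in one event C3'(ring A)–C1'' together with C2''–C3''.
Enabling feature: C1''H2–C2''H(OH) sits between C3' of ring A (the carbon between the two phenol oxygens) and the sp2 carbon C3'' of the 1,1-disubstituted alkene. It is a vinyl group that has taken up an aryl at CH2 and an alkenyl plus a heteroatom at CH, which is the retron of a conjunctive cross-coupling. Boron serves as temporary tether between vinyl and alkenyl and as placeholder for OH.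
Forward: 2-bromoresorcinol is C-acylated and MOM-protected (the bromine marks C3'). 6-Methylhept-5-en-2-one gives the alkenylboronate by Shapiro borylation, and vinylmagnesium bromide completes the borate. Coupling, C–B oxidation, Claisen–Schmidt condensation and MOM removal follow.
No ring is built. The chain is joined at C3'–C1'' and C2''–C3'' at once, then at Cα=Cβ. The enone comes after the peroxide step because alkaline H2O2 would epoxidise a chalcone.
Stereochemistry: the single stereocentre C2'' (R) is set by the chiral bisphosphine–palladium catalyst in the coupling and carried into C–O by stereoretentive oxidation. The E enone arises from E1cB dehydration.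

Key step: step 5

Assumption: the (SP,S'P) antipode of the MandyPhos ligand named in step 5 is taken to give the (R)-allylboronate; both antipodes are commercial, so the mirror-image ligand would be used should the sense of induction be the opposite.

**Step 1**
Reactants: 1 2-bromoresorcinol (2-bromobenzene-1,3-diol)
Product: 2 1-(3-bromo-2,4-dihydroxyphenyl)ethan-1-one
Conditions: AcOH, BF3·OEt2, 85 °C; aq. NaOAc work-up
Reagents that add atoms: acetic acid CC(=O)O
Why: Nencki-type Friedel–Crafts C-acylation; the two positions activated by the hydroxyls (ortho to one, para to the other) are equivalent by symmetry, so a single ketone should form, and bromoresorcinols tolerate strong acid in related Pechmann condensations.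

**Step 2**
Reactants: 2 1-(3-bromo-2,4-dihydroxyphenyl)ethan-1-one
Product: 3 1-[3-bromo-2,4-bis(methoxymethoxy)phenyl]ethan-1-one
Conditions: NaH (2.2 equiv), MOMCl, DMF, 0 °C → rt
Reagents that add atoms: chloromethyl methyl ether COCCl
Why: Williamson-type O-alkylation of the bis(phenoxide); NaH is chosen because the chelated, flanked 2-OH reacts poorly under amine base, and MOM ethers survive the borate, alkaline peroxide and KOH to come.

**Step 3**
Reactants: 4 6-methylhept-5-en-2-one
Product: 5 (E)-N'-(6-methylhept-5-en-2-ylidene)-2,4,6-triisopropylbenzenesulfonohydrazide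
Conditions: 2,4,6-iPr3C6H2SO2NHNH2, cat. HCl, MeOH, rt
Reagents that add atoms: 2,4,6-triisopropylbenzenesulfonohydrazide CC(C)c1cc(C(C)C)c(S(=O)(=O)NN)c(C(C)C)c1
Why: Acid-catalysed hydrazone condensation, which should give mainly the E isomer with the sulfonamide nitrogen syn to the methyl group, as the Shapiro step requires.

**Step 4**
Reactants: 5 (E)-N'-(6-methylhept-5-en-2-ylidene)-2,4,6-triisopropylbenzenesulfonohydrazide
Product: 7 4,4,5,5-tetramethyl-2-(6-methylhepta-1,5-dien-2-yl)-1,3,2-dioxaborolane, via vinyllithium 6 (not isolated)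
Conditions: n-BuLi (2.1 equiv), THF, −78 → 0 °C; then iPrOBpin, −78 °C → rt; 1 M HCl work-up
Reagents that add atoms: 2-isopropoxy-4,4,5,5-tetramethyl-1,3,2-dioxaborolane CC(C)OB1OC(C)(C)C(C)(C)O1
Why: Shapiro reaction; the syn-directed second deprotonation occurs at the methyl group, loss of sulfinate and N2 gives the 1,1-disubstituted vinyllithium, and electrophilic borylation traps it.

**Step 5**
Reactants: 7 4,4,5,5-tetramethyl-2-(6-methylhepta-1,5-dien-2-yl)-1,3,2-dioxaborolane; 8 vinylmagnesium bromide; 3 1-[3-bromo-2,4-bis(methoxymethoxy)phenyl]ethan-1-one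
Product: 10 1-{2,4-bis(methoxymethoxy)-3-[(2R)-7-methyl-3-methylidene-2-(4,4,5,5-tetramethyl-1,3,2-dioxaborolan-2-yl)oct-6-en-1-yl]phenyl}ethan-1-one, via sodium vinyl(alkenyl)borate 9 (not isolated)
Conditions: 7 (1.3 equiv), 8 (1.2 equiv), THF, 0 °C → rt; NaOTf, DMSO; then 3, Pd(OAc)2 (2 mol %), (SP,S'P)-1,1'-bis[bis(4-methoxy-3,5-dimethylphenyl)phosphino]-2,2'-bis[(R)-α-(dimethylamino)benzyl]ferrocene (a MandyPhos ligand, 2.4 mol %), 40–60 °C; short silica plug
Reagents that add atoms: none
Why: Oxidative addition of 3 to zerovalent palladium and bromide abstraction by NaOTf give a cationic arylpalladium species (divalent palladium) that binds the unsubstituted vinyl group of borate 9; this π-activation triggers an anti 1,2-metallate shift of the 1,1-disubstituted alkenyl group from boron to the vinyl CH carbon (C2''–C3'' bond) while palladium takes the terminal CH2, and reductive elimination then forms the C3'(ring A)–C1'' bond. The closest known reaction type is the palladium/MandyPhos-catalysed enantioselective conjunctive cross-coupling of bis(alkenyl)borates with aryl electrophiles to α-chiral allylboronates, in its variant for Grignard-derived borates and aryl bromides with NaOTf as halide scavenger. No ring is closed. The only new stereocentre, C2'', is set under catalyst control: the C2-symmetric ferrocenyl bisphosphine decides which enantiotopic face of the vinyl group palladium binds, and the migration is stereospecifically anti to the metal. Three selectivities are needed: site selectivity between the two alkenes on boron, secured because the metal binds the less substituted vinyl group and the more substituted alkenyl migrates (the remote trisubstituted alkene is a spectator); metallate shift over direct transmetalation, favoured by the wide-bite-angle ligand and the cationic metal centre; and tolerance of the methyl ketone, secured because the four-coordinate borate is fully formed before 3 is added (7 in slight excess over 8) and neither adds to nor enolises ketones. The position on ring A is not left to arene reactivity, since it is fixed by the bromine between the two OMOM groups.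

**Step 6**
Reactants: 10 1-{2,4-bis(methoxymethoxy)-3-[(2R)-7-methyl-3-methylidene-2-(4,4,5,5-tetramethyl-1,3,2-dioxaborolan-2-yl)oct-6-en-1-yl]phenyl}ethan-1-one
Product: 11 1-{3-[(2R)-2-hydroxy-7-methyl-3-methylideneoct-6-en-1-yl]-2,4-bis(methoxymethoxy)phenyl}ethan-1-one
Conditions: 30% H2O2, 3 M NaOH, THF, 0 °C → rt
Reagents that add atoms: hydrogen peroxide OO
Why: Stereoretentive boronate oxidation (1,2-shift of carbon from boron to oxygen without allylic transposition); the masked phenols exclude a Dakin reaction and no enone is yet present for Weitz–Scheffer epoxidation.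

**Step 7**
Reactants: 12 4-hydroxybenzaldehyde
Product: 13 4-(methoxymethoxy)benzaldehyde
Conditions: MOMCl, iPr2NEt, CH2Cl2, 0 °C → rt
Reagents that add atoms: chloromethyl methyl ether COCCl
Why: Standard O-alkylation of a phenol with MOMCl, giving the same protecting group as on ring A so that one final operation removes all three.

**Step 8**
Reactants: 11 1-{3-[(2R)-2-hydroxy-7-methyl-3-methylideneoct-6-en-1-yl]-2,4-bis(methoxymethoxy)phenyl}ethan-1-one; 13 4-(methoxymethoxy)benzaldehyde
Product: 14 (2E)-1-{3-[(2R)-2-hydroxy-7-methyl-3-methylideneoct-6-en-1-yl]-2,4-bis(methoxymethoxy)phenyl}-3-[4-(methoxymethoxy)phenyl]prop-2-en-1-one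
Conditions: KOH, EtOH/H2O, 0 °C → rt
Reagents that add atoms: none
Why: Claisen–Schmidt condensation; the methyl ketone is the only enolisable partner, E1cB dehydration gives the E enone under thermodynamic control, and the free carbinol and its stereocentre are inert to KOH.

**Step 9**
Reactants: 14 (2E)-1-{3-[(2R)-2-hydroxy-7-methyl-3-methylideneoct-6-en-1-yl]-2,4-bis(methoxymethoxy)phenyl}-3-[4-(methoxymethoxy)phenyl]prop-2-en-1-one
Product: 15 (2E)-1-{2,4-dihydroxy-3-[(2R)-2-hydroxy-7-methyl-3-methylideneoct-6-en-1-yl]phenyl}-3-(4-hydroxyphenyl)prop-2-en-1-one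
Conditions: 3 M aq. HCl, MeOH, rt → 40 °C
Reagents that add atoms: none
Why: Acid-catalysed acetal exchange of phenolic MOM ethers, standard for prenylated and geranylated chalcones; C2'' should keep its configuration because ionisation would give an allyl cation whose alkyl group sits on the central carbon and lends no stabilisation.

**Compound list**
1 | 2-bromoresorcinol | Oc1cccc(O)c1Br | starting material
2 | 1-(3-bromo-2,4-dihydroxyphenyl)ethan-1-one | CC(=O)c1ccc(O)c(Br)c1O | intermediate
3 | 1-[3-bromo-2,4-bis(methoxymethoxy)phenyl]ethan-1-one | CC(=O)c1ccc(OCOC)c(Br)c1OCOC | intermediate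
4 | 6-methylhept-5-en-2-one | CC(=O)CCC=C(C)C | starting material
5 | (E)-N'-(6-methylhept-5-en-2-ylidene)-2,4,6-triisopropylbenzenesulfonohydrazide | C/C(CCC=C(C)C)=N\NS(=O)(=O)c1c(C(C)C)cc(C(C)C)cc1C(C)C | intermediate
6 | (6-methylhepta-1,5-dien-2-yl)lithium | [Li]C(=C)CCC=C(C)C | intermediate
7 | 4,4,5,5-tetramethyl-2-(6-methylhepta-1,5-dien-2-yl)-1,3,2-dioxaborolane | C=C(CCC=C(C)C)B1OC(C)(C)C(C)(C)O1 | intermediate
8 | vinylmagnesium bromide | C=C[Mg]Br | starting material
9 | sodium ethenyl(6-methylhepta-1,5-dien-2-yl)(pinacolato)borate | [Na+].C=C[B-]1(C(=C)CCC=C(C)C)OC(C)(C)C(C)(C)O1 | intermediate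
10 | 1-{2,4-bis(methoxymethoxy)-3-[(2R)-7-methyl-3-methylidene-2-(4,4,5,5-tetramethyl-1,3,2-dioxaborolan-2-yl)oct-6-en-1-yl]phenyl}ethan-1-one | C=C(CCC=C(C)C)[C@H](B1OC(C)(C)C(C)(C)O1)Cc1c(OCOC)ccc(C(C)=O)c1OCOC | intermediate
11 | 1-{3-[(2R)-2-hydroxy-7-methyl-3-methylideneoct-6-en-1-yl]-2,4-bis(methoxymethoxy)phenyl}ethan-1-one | C=C(CCC=C(C)C)[C@H](O)Cc1c(OCOC)ccc(C(C)=O)c1OCOC | intermediate
12 | 4-hydroxybenzaldehyde | O=Cc1ccc(O)cc1 | starting material
13 | 4-(methoxymethoxy)benzaldehyde | COCOc1ccc(C=O)cc1 | intermediate
14 | (2E)-1-{3-[(2R)-2-hydroxy-7-methyl-3-methylideneoct-6-en-1-yl]-2,4-bis(methoxymethoxy)phenyl}-3-[4-(methoxymethoxy)phenyl]prop-2-en-1-one | C=C(CCC=C(C)C)[C@H](O)Cc1c(OCOC)ccc(C(=O)/C=C/c2ccc(OCOC)cc2)c1OCOC | intermediate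
15 | (2E)-1-{2,4-dihydroxy-3-[(2R)-2-hydroxy-7-methyl-3-methylideneoct-6-en-1-yl]phenyl}-3-(4-hydroxyphenyl)prop-2-en-1-one | C=C(CCC=C(C)C)[C@H](O)Cc1c(O)ccc(C(=O)/C=C/c2ccc(O)cc2)c1O | target

**Totals**
Total steps: 9.
Longest linear sequence: 6 steps (1, 2, 5, 6, 8, 9). The branch 3, 4, 5, 6, 8, 9 is equally long.

**Steps most likely to fail**

**Step 5.**
- Oxidative addition to the di-ortho-substituted aryl bromide may be slow, and alkene binding at the crowded arylpalladium may be hindered.
- Direct transfer of vinyl or alkenyl from boron (Suzuki–Miyaura pathway) could then overtake the metallate shift.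
- Facial selectivity could erode, and slow allylboration of the ketone by the product could set in at the higher temperature.

The fallback sets out from bromide 3 and vinyllithium 6 and comes back at alcohol 11. A Stille coupling of 3 with allyltributylstannane (Pd(PPh3)4, LiCl, DMF, 90 °C) should give 1-[3-allyl-2,4-bis(methoxymethoxy)phenyl]ethan-1-one F1. Lemieux–Johnson cleavage (OsO4 cat., NaIO4, 2,6-lutidine, dioxane/H2O) of its only alkene should give 2-[3-acetyl-2,6-bis(methoxymethoxy)phenyl]acetaldehyde F2. Quenching 6 with I2 should give 2-iodo-6-methylhepta-1,5-diene F3. A ligand-controlled asymmetric Nozaki–Hiyama–Kishi coupling of F2 with F3 (CrCl2, NiCl2 cat., chiral oxazoline sulfonamide ligand, Et3N, THF) should then give 11, since the alkenylchromium reagent adds to the aldehyde and spares the methyl ketone.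

**Step 9.**
- The freed ring A phenols may cyclise under acid onto the 1,1-disubstituted or the trisubstituted alkene (chroman formation).
- Methanol may add to the trisubstituted alkene.
- The chalcone may isomerise to the flavanone.

The fallback avoids acid altogether. It sets out from 2 and comes back at target 15. Silylation of 2 (TBSCl, imidazole, DMF) should give 1-[3-bromo-2,4-bis(tert-butyldimethylsilyloxy)phenyl]ethan-1-one F4. The coupling of step 5 with borate 9 should give 1-{2,4-bis(tert-butyldimethylsilyloxy)-3-[(2R)-7-methyl-3-methylidene-2-(4,4,5,5-tetramethyl-1,3,2-dioxaborolan-2-yl)oct-6-en-1-yl]phenyl}ethan-1-one F5. Non-basic oxidation with Me3NO (THF, rt → 50 °C) should give 1-{2,4-bis(tert-butyldimethylsilyloxy)-3-[(2R)-2-hydroxy-7-methyl-3-methylideneoct-6-en-1-yl]phenyl}ethan-1-one F6. Concentrated KOH in EtOH/H2O with unprotected aldehyde 12 should strip both aryl silyl ethers to 1-{2,4-dihydroxy-3-[(2R)-2-hydroxy-7-methyl-3-methylideneoct-6-en-1-yl]phenyl}ethan-1-one F7. In the same flask a protecting-group-free Claisen–Schmidt condensation should then give 15.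

**Step 4.**
- Regiocontrol in the second deprotonation may be incomplete.
- The solvent may protonate the vinyllithium before borylation.
- The small alkenylboronate may be lost on work-up.

The fallback sets out from ketone 4 and comes back at boronate 7. Kinetic enolisation (LDA, THF, −78 °C) and trapping with PhNTf2 should give 6-methylhepta-1,5-dien-2-yl trifluoromethanesulfonate F8. Miyaura borylation (B2pin2, PdCl2(PPh3)2, PPh3, KOPh, toluene, 50 °C) should then give 7.

**Further compounds**
F1 | step 5 | 1-[3-allyl-2,4-bis(methoxymethoxy)phenyl]ethan-1-one | C=CCc1c(OCOC)ccc(C(C)=O)c1OCOC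
F2 | step 5 | 2-[3-acetyl-2,6-bis(methoxymethoxy)phenyl]acetaldehyde | O=CCc1c(OCOC)ccc(C(C)=O)c1OCOC
F3 | step 5 | 2-iodo-6-methylhepta-1,5-diene | IC(=C)CCC=C(C)C
F4 | step 9 | 1-[3-bromo-2,4-bis(tert-butyldimethylsilyloxy)phenyl]ethan-1-one | CC(=O)c1ccc(O[Si](C)(C)C(C)(C)C)c(Br)c1O[Si](C)(C)C(C)(C)C
F5 | step 9 | 1-{2,4-bis(tert-butyldimethylsilyloxy)-3-[(2R)-7-methyl-3-methylidene-2-(4,4,5,5-tetramethyl-1,3,2-dioxaborolan-2-yl)oct-6-en-1-yl]phenyl}ethan-1-one | C=C(CCC=C(C)C)[C@H](B1OC(C)(C)C(C)(C)O1)Cc1c(O[Si](C)(C)C(C)(C)C)ccc(C(C)=O)c1O[Si](C)(C)C(C)(C)C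
F6 | step 9 | 1-{2,4-bis(tert-butyldimethylsilyloxy)-3-[(2R)-2-hydroxy-7-methyl-3-methylideneoct-6-en-1-yl]phenyl}ethan-1-one | C=C(CCC=C(C)C)[C@H](O)Cc1c(O[Si](C)(C)C(C)(C)C)ccc(C(C)=O)c1O[Si](C)(C)C(C)(C)C
F7 | step 9 | 1-{2,4-dihydroxy-3-[(2R)-2-hydroxy-7-methyl-3-methylideneoct-6-en-1-yl]phenyl}ethan-1-one | C=C(CCC=C(C)C)[C@H](O)Cc1c(O)ccc(C(C)=O)c1O
F8 | step 4 | 6-methylhepta-1,5-dien-2-yl trifluoromethanesulfonate | C=C(CCC=C(C)C)OS(=O)(=O)C(F)(F)F
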